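**Strategy.** The benzene ring is built, not functionalised. Its 1,2,3-pattern (O on C1, N on C2, the pyridin-4-yl group on C3, C4–C6 unsubstituted) maps onto a 6-aryl salicylate whose ester carbon hangs on C2. A TiCl4-mediated [3+3] cyclocondensation joins the bis(trimethylsilyl) dienol ether of methyl acetoacetate (supplying C6, C1, C2) to a pyridyl β-keto acetal (supplying C3, C4, C5). It forges C5–C6 and C2–C3, closes the ring and aromatises in one operation. The keto acetal comes from 4-acetyl-2-methylpyridine by formylation and acetalisation. A Curtius rearrangement then exchanges the ester carbon on C2 for nitrogen, and N-decanoylation completes the target.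

Key step: step 5

Remark: the target is achiral, so no stereocentre has to be set. The enol ether geometries of 2, 3 and 4 and the transient sp3 centres of 9 and 10 are of no consequence and are left undefined in the SMILES. In step 5 the water formally lost on aromatisation is taken up by the two silyl groups, so the net by-products are two methanol and hexamethyldisiloxane.

Step 1
Reactants: 1 methyl acetoacetate
Product: 2 methyl 3-(trimethylsilyloxy)but-2-enoate
Conditions: Me3SiCl, Et3N, hexane, rt
Reagents that add atoms: chlorotrimethylsilane, C[Si](C)(C)Cl
Why: Soft enolisation of the β-keto ester by Et3N and O-silylation by Me3SiCl (silyl enol ether formation) should give the conjugated, distillable enol ether, whose double-bond geometry does not matter for the next step.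

Step 2
Reactants: 2 methyl 3-(trimethylsilyloxy)but-2-enoate
Product: 4 diene 1-methoxy-1,3-bis(trimethylsilyloxy)buta-1,3-diene, via lithium dienolate 3 (not isolated)
Conditions: LiN(i-Pr)2, THF, −78 °C; then Me3SiCl, −78 °C to rt
Reagents that add atoms: chlorotrimethylsilane, C[Si](C)(C)Cl
Why: Kinetic γ-deprotonation of the vinylogous ester by the lithium amide and O-silylation of the resulting ester dienolate is the standard entry to 1,3-bis(silyloxy)-1,3-dienes; the moisture-sensitive diene should be freed from LiCl by filtration in hexane and used at once.

Step 3
Reactants: 5 ketone 1-(2-methylpyridin-4-yl)ethanone; 6 methyl formate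
Product: 7 sodium (Z)-3-(2-methylpyridin-4-yl)-3-oxoprop-1-en-1-olate
Conditions: NaOMe, THF, 0 °C to rt; solid collected by filtration
Reagents that add atoms: sodium methoxide, [Na+].[O-]C
Why: Crossed Claisen condensation of the methyl ketone enolate with a non-enolisable formate, pulled forward by precipitation of the stabilised sodium enolate; the ring methyl group is far less acidic than the acetyl group and should stay untouched.

Step 4
Reactants: 7 sodium (Z)-3-(2-methylpyridin-4-yl)-3-oxoprop-1-en-1-olate
Product: 8 keto acetal 3,3-dimethoxy-1-(2-methylpyridin-4-yl)propan-1-one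
Conditions: HCl (3 M in MeOH, 3 equiv), MeOH, −10 °C to rt; then NaHCO3
Reagents that add atoms: methanol, CO
Why: Acid-catalysed acetalisation in excess methanol should take place only at the formyl carbon, which is far more electrophilic than the aryl ketone, while the pyridine is protonated during the reaction and released again by the NaHCO3 neutralisation before concentration.

Step 5
Reactants: 4 diene 1-methoxy-1,3-bis(trimethylsilyloxy)buta-1,3-diene; 8 keto acetal 3,3-dimethoxy-1-(2-methylpyridin-4-yl)propan-1-one
Product: 11 methyl 2-hydroxy-6-(2-methylpyridin-4-yl)benzoate, via keto ester adduct 9 (not isolated), via cyclohexanone aldol 10 (not isolated)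
Conditions: TiCl4 (2.5 equiv), 4 (1.5 equiv), CH2Cl2, −78 °C to rt; then aq. NaHCO3
Reagents that add atoms: none
Why: TiCl4, used in excess because one equivalent is bound by the pyridine nitrogen, ionises the acetal of 8 to an oxocarbenium ion, which is captured by the terminal carbon of diene 4 in a vinylogous Mukaiyama aldol-type addition to give keto ester 9 as its titanium enolate. The central carbon of that β-keto ester enolate then adds to the pyridyl ketone in an intramolecular aldol reaction, a 6-(enolendo)-exo-trig closure that forms carbocycle 10; β-elimination of methanol and dehydration of the tertiary carbinol, both driven by aromatisation, should deliver the phenol. The closest known reaction type is the Lewis acid [3+3] cyclocondensation of 1,3-bis(silyloxy)-1,3-dienes with β-keto acetals or 3-silyloxy enones to give 6-substituted salicylates. No stereocentre survives, since the three sp3 centres of 10 are erased on aromatisation. The step needs regioselectivity (aryl beside the ester, not para to it), and the substrate secures it: the ionised acetal is the stronger electrophile and the diene terminus the stronger nucleophile, so they pair first and leave the electron-poor pyridyl ketone for the ring-closing aldol.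

Step 6
Reactants: 11 methyl 2-hydroxy-6-(2-methylpyridin-4-yl)benzoate
Product: 12 acid 2-hydroxy-6-(2-methylpyridin-4-yl)benzoic acid
Conditions: NaOH (6 equiv), MeOH/H2O, reflux; then HCl to pH 4–5
Reagents that add atoms: sodium hydroxide, [Na+].[OH-]
Why: Saponification (ester hydrolysis by acyl–oxygen cleavage) under forcing aqueous base, as the doubly ortho-substituted, phenoxide-deactivated ester requires, followed by precipitation of the zwitterionic acid near its isoelectric point.

Step 7
Reactants: 12 acid 2-hydroxy-6-(2-methylpyridin-4-yl)benzoic acid
Product: 15 benzoxazolone 4-(2-methylpyridin-4-yl)-1,3-benzoxazol-2(3H)-one, via acyl azide 13 (not isolated), via isocyanate 14 (not isolated)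
Conditions: (PhO)2P(O)N3, Et3N, 1,4-dioxane, rt then 100 °C
Reagents that add atoms: diphenylphosphoryl azide, [N-]=[N+]=NP(=O)(Oc1ccccc1)Oc1ccccc1
Why: The carboxylate is converted by the phosphoryl azide into acyl azide 13, which undergoes Curtius rearrangement with retention of the ring position to isocyanate 14, and the neighbouring phenol adds intramolecularly to close the cyclic carbamate, a sequence established for salicylic acids.

Step 8
Reactants: 15 benzoxazolone 4-(2-methylpyridin-4-yl)-1,3-benzoxazol-2(3H)-one
Product: 16 aminophenol 2-amino-3-(2-methylpyridin-4-yl)phenol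
Conditions: NaOH (4 M aq), EtOH, reflux, Ar; then HCl to pH 7–8
Reagents that add atoms: none
Why: Base hydrolysis of the cyclic carbamate (hydroxide adds to the carbonyl, the phenoxide leaves, the carbamate salt loses carbonate) should free the aminophenol, which is kept under argon because it is prone to oxidation and is carried forward crude.

Step 9
Reactants: 16 aminophenol 2-amino-3-(2-methylpyridin-4-yl)phenol; 17 decanoyl chloride
Product: 18 echinoclathrine A
Conditions: 17 (1.0 equiv), NaHCO3, THF/H2O, 0 °C to rt
Reagents that add atoms: none
Why: N-Acylation under Schotten–Baumann-type conditions at near-neutral pH, where the aniline nitrogen outcompetes the un-ionised phenol, and any O-acyl product should shift to nitrogen by the O-to-N acyl migration typical of 2-aminophenols.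

**Compound list**

1 | methyl acetoacetate (methyl 3-oxobutanoate) | COC(=O)CC(C)=O | starting material
2 | methyl 3-(trimethylsilyloxy)but-2-enoate (E/Z mixture, geometry of no consequence) | COC(=O)C=C(C)O[Si](C)(C)C | intermediate
3 | lithium 1-methoxy-3-(trimethylsilyloxy)buta-1,3-dien-1-olate (formed in the flask, not isolated) | [Li+].[O-]C(OC)=CC(=C)O[Si](C)(C)C | intermediate
4 | 1-methoxy-1,3-bis(trimethylsilyloxy)buta-1,3-diene (geometry at C1=C2 of no consequence) | COC(O[Si](C)(C)C)=CC(=C)O[Si](C)(C)C | intermediate
5 | 1-(2-methylpyridin-4-yl)ethanone | CC(=O)c1ccnc(C)c1 | starting material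
6 | methyl formate | COC=O | starting material
7 | sodium (Z)-3-(2-methylpyridin-4-yl)-3-oxoprop-1-en-1-olate | [Na+].[O-]/C=C\C(=O)c1ccnc(C)c1 | intermediate
8 | 3,3-dimethoxy-1-(2-methylpyridin-4-yl)propan-1-one | COC(OC)CC(=O)c1ccnc(C)c1 | intermediate
9 | methyl 5-methoxy-7-(2-methylpyridin-4-yl)-3,7-dioxoheptanoate (racemic, present as its titanium enolate, not isolated) | COC(=O)CC(=O)CC(OC)CC(=O)c1ccnc(C)c1 | intermediate
10 | methyl 2-hydroxy-4-methoxy-2-(2-methylpyridin-4-yl)-6-oxocyclohexane-1-carboxylate (mixture of racemic diastereomers, not isolated) | COC(=O)C1C(=O)CC(OC)CC1(O)c1ccnc(C)c1 | intermediate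
11 | methyl 2-hydroxy-6-(2-methylpyridin-4-yl)benzoate | COC(=O)c1c(O)cccc1-c1ccnc(C)c1 | intermediate
12 | 2-hydroxy-6-(2-methylpyridin-4-yl)benzoic acid | OC(=O)c1c(O)cccc1-c1ccnc(C)c1 | intermediate
13 | 2-hydroxy-6-(2-methylpyridin-4-yl)benzoyl azide (not isolated) | [N-]=[N+]=NC(=O)c1c(O)cccc1-c1ccnc(C)c1 | intermediate
14 | 2-isocyanato-3-(2-methylpyridin-4-yl)phenol (not isolated) | O=C=Nc1c(O)cccc1-c1ccnc(C)c1 | intermediate
15 | 4-(2-methylpyridin-4-yl)-1,3-benzoxazol-2(3H)-one | O=C1Nc2c(-c3ccnc(C)c3)cccc2O1 | intermediate
16 | 2-amino-3-(2-methylpyridin-4-yl)phenol | Nc1c(O)cccc1-c1ccnc(C)c1 | intermediate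
17 | decanoyl chloride | CCCCCCCCCC(=O)Cl | starting material
18 | echinoclathrine A, N-[2-hydroxy-6-(2-methylpyridin-4-yl)phenyl]decanamide | CCCCCCCCCC(=O)Nc1c(O)cccc1-c1ccnc(C)c1 | target

**Step count**

Total step count: 9. Longest linear sequence: 7 steps (from 5 through steps 3–9, or equally from 1 through steps 1, 2 and 5–9).

**Steps most likely to fail**

Step 5 (the annulation). The pyridine nitrogen may bind the Lewis acid so firmly that the substrate leaves solution as an unreactive titanium complex. The acid-sensitive diene may be desilylated before it meets the oxocarbenium ion. Aromatisation may also stall at the cyclohexanone stage. The fallback is a base-mediated [3+3] benzannulation that needs neither Lewis acid nor silyl diene. It sets out from sodium enolate 7, which is condensed with dimethyl 3-oxopentanedioate (COC(=O)CC(=O)CC(=O)OC) and NaOMe in MeOH, then acidified with HCl. The sequence is Knoevenagel-type condensation at the formyl carbon, intramolecular aldol at the pyridyl ketone and dehydration; the dinucleophile is symmetric, so regiochemistry is not an issue. This should give dimethyl 2-hydroxy-4-(2-methylpyridin-4-yl)benzene-1,3-dicarboxylate F1. The ester on C1, flanked only by OH and H, is saponified selectively with LiOH in THF/H2O at rt to 2-hydroxy-3-(methoxycarbonyl)-4-(2-methylpyridin-4-yl)benzoic acid F2. Copper-catalysed protodecarboxylation of this salicylic acid (Cu2O, 1,10-phenanthroline, NMP/quinoline, 170 °C) removes the surplus carboxyl group, and the route is rejoined at 11.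

Step 7 (Curtius rearrangement and ring closure). Azide transfer to the doubly ortho-substituted, poorly soluble zwitterionic carboxylate may be slow. The phenol may be phosphorylated in competition, or the isocyanate may be intercepted intermolecularly to give ureas. The fallback is a Hofmann rearrangement that avoids carboxyl activation. It sets out from ester 11, which is heated with concentrated NH3 in MeOH in a sealed vessel (ammonolysis assisted by the ortho-hydroxyl group) to give 2-hydroxy-6-(2-methylpyridin-4-yl)benzamide F3. Treatment with NaOCl and NaOH in water at 0 °C gives N-chloro-2-hydroxy-6-(2-methylpyridin-4-yl)benzamide F4, which is not isolated. On warming it rearranges to isocyanate 14, and capture by the neighbouring phenoxide rejoins the route at benzoxazolone 15.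

Step 4 (acetalisation). The acetal may lose methanol to the β-methoxy enone. The liberated keto aldehyde may self-condense under acid. The acetal may also hydrolyse back while the pyridinium salt is neutralised. The fallback builds the acetal carbon under aprotic conditions and bypasses 7. It sets out from ketone 5, which is converted with Me3SiOTf and Et3N in CH2Cl2 at 0 °C into 2-methyl-4-[1-(trimethylsilyloxy)ethenyl]pyridine F5. A Mukaiyama-type addition of this silyl enol ether to trimethyl orthoformate (COC(OC)OC), promoted by BF3·OEt2 (2.2 equiv, one of them taken by the pyridine) in CH2Cl2 at −78 °C, should give the keto acetal directly, and the route is rejoined at 8.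

**Further compounds**

F1 | step 5 | dimethyl 2-hydroxy-4-(2-methylpyridin-4-yl)benzene-1,3-dicarboxylate | COC(=O)c1ccc(-c2ccnc(C)c2)c(C(=O)OC)c1O
F2 | step 5 | 2-hydroxy-3-(methoxycarbonyl)-4-(2-methylpyridin-4-yl)benzoic acid | COC(=O)c1c(-c2ccnc(C)c2)ccc(C(=O)O)c1O
F3 | step 7 | 2-hydroxy-6-(2-methylpyridin-4-yl)benzamide | NC(=O)c1c(O)cccc1-c1ccnc(C)c1
F4 | step 7 | N-chloro-2-hydroxy-6-(2-methylpyridin-4-yl)benzamide | ClNC(=O)c1c(O)cccc1-c1ccnc(C)c1
F5 | step 4 | 2-methyl-4-[1-(trimethylsilyloxy)ethenyl]pyridine | C=C(O[Si](C)(C)C)c1ccnc(C)c1
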